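**Retrosynthetic overview**
1. 15 ⇒ 14 (remove the silyl ether) ⇒ cut the side-chain CH2–C(=O) bond to give 3-formyltetronic acid 13 and terminal alkene 4. They are joined by rhodium-catalysed hydroacylation. The formyl carbon, normally an acceptor, reacts with reversed polarity as an acyl-rhodium hydride, so no carbanionic chain reagent meets the acidic head group.
2. Enabling feature: on the furanone ring (ring A) the enolic O–H at C4 stands next to C3, which carries the exocyclic carbonyl carbon. The unit O4–C4=C3–C(=O) is a vinylogous salicylaldehyde and can hold rhodium in a five-membered O,C-chelate (Rh, O4, C4, C3, acyl C).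
3. 13 ⇒ 11 (aminomethylenation at C3, then hydrolysis) ⇒ 10 ⇒ β-keto ester 8 ⇒ (S)-glycerate acetonide 5 + methyl acetate 6 (Claisen condensation). C5 comes from the chiral pool.
4. 4 ⇒ (S)-2-methylbutyl Grignard reagent 3 + 11-bromoundec-1-ene 2 (copper-catalysed sp3–sp3 coupling). The chain stereocentre comes from the chiral pool.
5. Ring order: ring A, the only ring of the target, is closed early (step 3, lactonisation) as the temporary dioxolane of 5 is opened. The key step closes no ring.

Key step: step 7

Remark: all tricarbonyl compounds are drawn as the 4-hydroxy-3-acyl enol tautomer used in the target SMILES. The push–pull exocyclic C=C of 12 has no fixed geometry and is drawn without one.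

Step 1
Reactants: 1 (S)-1-bromo-2-methylbutane; 2 11-bromoundec-1-ene
Product: 4 (S)-13-methylpentadec-1-ene, via Grignard reagent 3 (not isolated)
Conditions: 1, Mg turnings, THF, 45 °C; then 2, Li2CuCl4 (3 mol %), THF/NMP, 0 °C → rt
Reagents that add atoms: none
Why: Copper-catalysed Grignard–alkyl bromide cross-coupling (Kochi-type sp3–sp3 coupling) is reliable for unhindered primary bromides and leaves the terminal alkene alone; the stereocentre of 1 lies β to magnesium, takes no part in bond formation and is carried over unchanged as the (S)-centre of the anteiso terminus.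

Step 2
Reactants: 5 methyl (S)-2,2-dimethyl-1,3-dioxolane-4-carboxylate; 6 methyl acetate
Product: 8 methyl 3-[(S)-2,2-dimethyl-1,3-dioxolan-4-yl]-3-oxopropanoate, via lithium enolate 7 (not isolated)
Conditions: 6 (2.5 equiv), LiN(iPr)2 (2.5 equiv), THF, −78 °C; then 5, −78 → −40 °C; AcOH quench at −78 °C
Reagents that add atoms: none
Why: Crossed Claisen condensation, in which the preformed ester enolate adds to the more electrophilic α-alkoxy ester at low temperature and the β-keto ester is at once stored as its central enolate, which shields the neighbouring dioxolane stereocentre (no new stereocentre).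

Step 3
Reactants: 8 methyl 3-[(S)-2,2-dimethyl-1,3-dioxolan-4-yl]-3-oxopropanoate
Product: 10 (S)-4-hydroxy-5-(hydroxymethyl)furan-2(5H)-one, via dihydroxy keto ester 9 (not isolated)
Conditions: TFA/H2O (9:1), 0 °C → rt; evaporation, co-evaporation with MeOH/toluene
Reagents that add atoms: none
Why: Acid-catalysed acetonide hydrolysis followed by spontaneous 5-exo-trig lactonisation of the secondary hydroxyl onto the methyl ester (the standard tetronic acid synthesis from γ-hydroxy-β-keto esters); the conjugated five-membered enol lactone is the thermodynamic sink over the six-membered lactone, and C5 keeps its configuration because its C–O bond is never broken.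

Step 4
Reactants: 10 (S)-4-hydroxy-5-(hydroxymethyl)furan-2(5H)-one
Product: 11 (S)-5-{[(tert-butyldiphenylsilyl)oxy]methyl}-4-hydroxyfuran-2(5H)-one
Conditions: TBDPSCl (1.1 equiv), imidazole (2.5 equiv), DMF, 0 °C → rt; aq. citric acid work-up
Reagents that add atoms: tert-butyl(chloro)diphenylsilane (TBDPSCl), CC(C)(C)[Si](Cl)(c1ccccc1)c1ccccc1
Why: Standard imidazole-promoted silylation, in which the primary alcohol is silylated irreversibly while any silyl enol ether formed at O4 is labile and falls off in the acidic work-up.

Step 5
Reactants: 11 (S)-5-{[(tert-butyldiphenylsilyl)oxy]methyl}-4-hydroxyfuran-2(5H)-one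
Product: 12 (S)-5-{[(tert-butyldiphenylsilyl)oxy]methyl}-3-[(dimethylamino)methylidene]furan-2,4(3H,5H)-dione
Conditions: Me2NCH(OMe)2 (1.2 equiv), CH2Cl2, 0 °C → rt
Reagents that add atoms: N,N-dimethylformamide dimethyl acetal, COC(OC)N(C)C
Why: Enaminone formation from a cyclic 1,3-dicarbonyl compound and an amide acetal, in which the nucleophilic C3 attacks the methoxyiminium ion released by the acidic enol; the mild near-neutral medium should leave C5 untouched.

Step 6
Reactants: 12 (S)-5-{[(tert-butyldiphenylsilyl)oxy]methyl}-3-[(dimethylamino)methylidene]furan-2,4(3H,5H)-dione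
Product: 13 (S)-5-{[(tert-butyldiphenylsilyl)oxy]methyl}-4-hydroxy-2-oxo-2,5-dihydrofuran-3-carbaldehyde
Conditions: 1 M HCl (aq)/THF, rt
Reagents that add atoms: water, O
Why: Hydrolysis of a doubly activated vinylogous amide by addition–elimination of water at the exocyclic carbon, a known entry to 2-formyl-1,3-dicarbonyl compounds; acidic conditions avoid enolisation at C5 and the TBDPS ether tolerates dilute acid.

Step 7
Reactants: 13 (S)-5-{[(tert-butyldiphenylsilyl)oxy]methyl}-4-hydroxy-2-oxo-2,5-dihydrofuran-3-carbaldehyde; 4 (S)-13-methylpentadec-1-ene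
Product: 14 (S)-5-{[(tert-butyldiphenylsilyl)oxy]methyl}-4-hydroxy-3-[(S)-14-methylhexadecanoyl]furan-2(5H)-one
Conditions: 4 (1.5 equiv), [Rh(cod)Cl]2 (2.5 mol %), O,O'-[(R)-1,1'-binaphthyl-2,2'-diyl] N,N-bis[(R)-1-phenylethyl]phosphoramidite (6 mol %), iPr2NEt (1.1 equiv), 1,2-dichloroethane, 70 °C, Ar; then 1 M HCl work-up
Reagents that add atoms: none
Why: Proposed new method: deprotonated 13 binds monovalent rhodium through O4, the formyl C–H bond adds oxidatively to give a five-membered O,C-chelated acyl rhodium hydride (trivalent rhodium; ring atoms Rh, O4, C4, C3, acyl C), alkene 4 inserts into Rh–H with rhodium going to the terminal carbon, and C–C reductive elimination joins that CH2 to the acyl carbon before the product enolate is displaced by fresh substrate. The closest known reaction type is the chelation-assisted rhodium/phosphoramidite hydroacylation of unactivated 1-alkenes with salicylaldehydes, of which the O4–C4=C3–CHO unit of 13 is the vinylogous-acid counterpart; what is new is the aldehyde class, a strongly acidic heterocyclic β-hydroxy enal. No ring of the target is closed (only the transient rhodacycle) and no stereocentre is created, so the step only has to leave the two existing centres alone: C5 is safe because 13 reacts as its mono-anion, which an amine cannot deprotonate a second time, and the chain centre lies ten methylene groups away from the alkene. The selectivities needed are linear over branched insertion, secured by the unbiased terminal alkene and the bulky monodentate ligand, and hydroacylation over decarbonylation, secured by the chelate, because loss of CO would have to contract the five-membered rhodacycle to a four-membered one. Full neutralisation with iPr2NEt protects the acid-labile P–N bond of the ligand, and the silyl ether keeps the salt soluble and stops the primary alcohol from condensing with the formyl group. In one neutral, fully atom-economic operation the step installs the whole C16 chain and the ketone at its final oxidation level on a head group whose acidic enol and lactone would not tolerate the Grignard or organolithium reagent that normal polarity would demand.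

Step 8
Reactants: 14 (S)-5-{[(tert-butyldiphenylsilyl)oxy]methyl}-4-hydroxy-3-[(S)-14-methylhexadecanoyl]furan-2(5H)-one
Product: 15 (S)-4-hydroxy-5-(hydroxymethyl)-3-[(S)-14-methylhexadecanoyl]furan-2(5H)-one (target)
Conditions: HF·pyridine, THF, 0 °C → rt (plastic vessel); purification on acid-washed silica or reversed phase
Reagents that add atoms: none
Why: Fluoride-driven silyl ether cleavage under weakly acidic, non-basic conditions, which should spare the 3-acyltetronic acid, the lactone and the C5 stereocentre.

**Compound list**
1 | (S)-1-bromo-2-methylbutane | CC[C@H](C)CBr | starting material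
2 | 11-bromoundec-1-ene | C=CCCCCCCCCCBr | starting material
3 | (S)-2-methylbutylmagnesium bromide | CC[C@H](C)C[Mg]Br | intermediate
4 | (S)-13-methylpentadec-1-ene | CC[C@H](C)CCCCCCCCCCC=C | intermediate
5 | methyl (S)-2,2-dimethyl-1,3-dioxolane-4-carboxylate | COC(=O)[C@@H]1COC(C)(C)O1 | starting material
6 | methyl acetate | COC(C)=O | starting material
7 | lithium enolate of methyl acetate | [Li+].[O-]C(=C)OC | intermediate
8 | methyl 3-[(S)-2,2-dimethyl-1,3-dioxolan-4-yl]-3-oxopropanoate | COC(=O)CC(=O)[C@@H]1COC(C)(C)O1 | intermediate
9 | methyl (S)-4,5-dihydroxy-3-oxopentanoate | COC(=O)CC(=O)[C@@H](O)CO | intermediate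
10 | (S)-4-hydroxy-5-(hydroxymethyl)furan-2(5H)-one | O=C1C=C(O)[C@H](CO)O1 | intermediate
11 | (S)-5-{[(tert-butyldiphenylsilyl)oxy]methyl}-4-hydroxyfuran-2(5H)-one | O=C1C=C(O)[C@H](CO[Si](c2ccccc2)(c2ccccc2)C(C)(C)C)O1 | intermediate
12 | (S)-5-{[(tert-butyldiphenylsilyl)oxy]methyl}-3-[(dimethylamino)methylidene]furan-2,4(3H,5H)-dione | CN(C)C=C1C(=O)[C@H](CO[Si](c2ccccc2)(c2ccccc2)C(C)(C)C)OC1=O | intermediate
13 | (S)-5-{[(tert-butyldiphenylsilyl)oxy]methyl}-4-hydroxy-2-oxo-2,5-dihydrofuran-3-carbaldehyde | O=CC1=C(O)[C@H](CO[Si](c2ccccc2)(c2ccccc2)C(C)(C)C)OC1=O | intermediate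
14 | (S)-5-{[(tert-butyldiphenylsilyl)oxy]methyl}-4-hydroxy-3-[(S)-14-methylhexadecanoyl]furan-2(5H)-one | CC[C@H](C)CCCCCCCCCCCCC(=O)C1=C(O)[C@H](CO[Si](c2ccccc2)(c2ccccc2)C(C)(C)C)OC1=O | intermediate
15 | (S)-4-hydroxy-5-(hydroxymethyl)-3-[(S)-14-methylhexadecanoyl]furan-2(5H)-one | CC[C@H](C)CCCCCCCCCCCCC(=O)C1=C(O)[C@H](CO)OC1=O | target

Total step count: 8. Longest linear sequence: 7 (steps 2 to 8). Step 1 is the convergent branch.

**Steps most likely to fail**

1. Step 7.
   - Risks: oxidative addition of the electron-poor, delocalised formyl enolate may be slow. The acyl rhodium hydride may lose CO and deactivate the catalyst. The strongly chelating product may hold rhodium back. Rhodium hydride may isomerise the alkene to unreactive internal isomers.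
   - Fallback (known chemistry): it sets out from Grignard reagent 3 and tetronic acid 11 and comes back at 14. Reagent 3 is coupled (Li2CuCl4 cat., THF) with commercial 12-bromododecanoic acid, deprotonated beforehand with MeMgCl, to give (S)-14-methylhexadecanoic acid F1. Steglich esterification of F1 with 11 (DCC, DMAP cat., CH2Cl2) gives the enol ester (S)-2-{[(tert-butyldiphenylsilyl)oxy]methyl}-5-oxo-2,5-dihydrofuran-3-yl (S)-14-methylhexadecanoate F2. With more DMAP and Et3N, F2 undergoes the established Fries-type O-to-C acyl migration to 14.

2. Step 6.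
   - Risks: the hydrolysis may stall, or water may add to the liberated formyl group and trigger retro-Claisen loss of formate back to 11.
   - Fallback: it sets out from 11 and comes back at 13. Heating 11 in neat triethyl orthoformate with removal of ethanol gives the enol ether (S)-5-{[(tert-butyldiphenylsilyl)oxy]methyl}-3-(ethoxymethylidene)furan-2,4(3H,5H)-dione F3. Its much better leaving group allows hydrolysis in wet THF at rt without acid or base, so 13 is released under conditions that do not favour deformylation.

3. Step 2.
   - Risks: the ester enolate may act as a base. This would deprotonate 5 at the dioxolane carbon and cause epimerisation or β-elimination with ring opening.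
   - Fallback: it sets out from 5 and comes back at 8. Saponification (LiOH, THF/H2O, 0 °C; careful acidification) gives (S)-2,2-dimethyl-1,3-dioxolane-4-carboxylic acid F4. Carbonyldiimidazole converts F4 to (S)-(2,2-dimethyl-1,3-dioxolan-4-yl)(1H-imidazol-1-yl)methanone F5. Neutral decarboxylative Claisen condensation (Masamune–Brooks reaction: KO2CCH2CO2Me, MgCl2, Et3N, MeCN, rt) then gives 8 without any strong base.

**Further compounds**
F1 | step 7 | (S)-14-methylhexadecanoic acid | CC[C@H](C)CCCCCCCCCCCCC(=O)O
F2 | step 7 | (S)-2-{[(tert-butyldiphenylsilyl)oxy]methyl}-5-oxo-2,5-dihydrofuran-3-yl (S)-14-methylhexadecanoate | CC[C@H](C)CCCCCCCCCCCCC(=O)OC1=CC(=O)O[C@H]1CO[Si](c2ccccc2)(c2ccccc2)C(C)(C)C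
F3 | step 6 | (S)-5-{[(tert-butyldiphenylsilyl)oxy]methyl}-3-(ethoxymethylidene)furan-2,4(3H,5H)-dione | CCOC=C1C(=O)[C@H](CO[Si](c2ccccc2)(c2ccccc2)C(C)(C)C)OC1=O
F4 | step 2 | (S)-2,2-dimethyl-1,3-dioxolane-4-carboxylic acid | OC(=O)[C@@H]1COC(C)(C)O1
F5 | step 2 | (S)-(2,2-dimethyl-1,3-dioxolan-4-yl)(1H-imidazol-1-yl)methanone | O=C(n1ccnc1)[C@@H]2COC(C)(C)O2
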